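The closed stirred flasks gamma, alpha and eta had already run near this charge, and gamma carried the same charge as the set-ups asked about, which differ in vessel, feed and time.

| setting | gamma | alpha | eta | north-east | north | south-west | south-east |
|---|---|---|---|---|---|---|---|
| starting material | 20 mM | 13 mM | 30 mM | 20 mM | 20 mM | 20 mM | 20 mM |
| partner | 30 mM | 30 mM | 30 mM | 30.0 mM (fed, over 0.500 h) | 30.0 mM | 30.0 mM | 30.0 mM |
| second reagent | 10 mM | 10 mM | 10 mM | 10.0 mM | 10.0 mM | 10.0 mM | 10.0 mM |
| third reagent | 22 mM | 22 mM | 22 mM | 22.0 mM | 22.0 mM | 22.0 mM | 22.0 mM |
| remark | run made earlier | run made earlier | run made earlier | all but partner at the start; partner goes in evenly over 0.500 h, the run ends at 1.0 h | a single well-mixed tank run continuously and read at steady state, 1.0 h in it on average | everything together in a closed stirred flask, run for 1.0 h | a single well-mixed tank run continuously and read at steady state, 3.00 h in it on average |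
| time |  |  |  | 1.0 h |  | 1.0 h |  |

- gamma (time / min: intermediate A / %, target / %): 5.00: 16.7, 0.3; 12.0: 31.0, 0.3; 25.0: 47.1, 0; 60.0: 60.5, 6.4
- alpha (time / min: intermediate A / %, target / %): 10.0: 27.7, 0.2; 20.0: 42.7, 0; 25.0: 49.2, 1.0; 40.0: 57.6, 2.9
- eta (time / min: intermediate A / %, target / %): 10.0: 24.9, 0.4; 20.0: 38.1, 0; 25.0: 43.8, 0; 40.0: 51.2, 0

(scatter of a reading: 1 percentage point)

- the stated concentrations are those of everything mixed, before any reaction; amounts are the same in each set-up
- the feed brings no volume worth counting
- the earlier runs were made in a closed, stirred flask

- the set-up with the highest amount of intermediate A at the outlet or at the end, in percent of the starting material put in ("none" if the first two lie within 2 percentage points) (north-east / north / south-west / south-east / none)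
- amount of intermediate A at the outlet or at the end, in percent of the starting material put in, north-east
- amount of intermediate A at the outlet or at the end, in percent of the starting material put in, north
- amount of intermediate A at the outlet or at the end, in percent of the starting material put in, south-west
- amount of intermediate A at the outlet or at the end, in percent of the starting material put in, south-east

From the first gamma reading, 16.7 % at 5.00 min, I reckoned 2.19 for a hold of 1.0 h. This N is a Damköhler number, the pseudo-first-order rate constant of forming intermediate A at full partner charge multiplied by the hold time. It says how many e-foldings of starting material the vessel allows. With partner held at its charge, a flask could convert 88.8 % and a tank 68.7 %.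

I then tested whether N was enough. Gamma at 60.0 min held 66.9 % as intermediate A and target together, less than that 88.8 %. Its kept share r, intermediate A over the ceiling, was 0.681. At 25.0 min the same reckoning gave 0.786, so r fell with age and one number was not enough.

Using r, I expected 46.8 % from the north tank. The feed cut N to 1.64 for north-east, giving 54.9 %. South-east, at N = 6.58, gave 59.1 %, which I distrusted because r at 60.0 min stood lower than at 25.0 min. I ranked south-west first, at the gamma reading.

The forecast named south-west, with 54 %, 46 %, 60.5 % and 51 % in the order asked, noting of south-east that “Some target leakage is possible”.

The simulation gave south-west as best, with 54.8 %, 42.5 %, 59.4 % and 44.0 %. The forecast and the flask parted on south-east, by 7 percentage points.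

    starting material + partner → intermediate A (k = 1.24 M⁻¹ min⁻¹)
    second reagent + intermediate A → intermediate B (k = 0.702 M⁻¹ min⁻¹)
    third reagent + intermediate B → target (k = 1.35 M⁻¹ min⁻¹)
    starting material + second reagent → side product A (k = 0.302 M⁻¹ min⁻¹)
    starting material + target → side product B (k = 1.25 M⁻¹ min⁻¹)

In south-west at 0.243 h, starting material had a half-life of 0.41 h by the partner step, while intermediate A had 1.8 h by the second-reagent step, a longer time. At 1.00 h in south-west, intermediate A was made 1.48 times faster than it was used up, each step taken net. At N = 2.19, south-west kept 0.669 of its ceiling. The neighbour of south-west with 6.0 mM of second reagent, its other charges and time held, has the same N and kept 0.742, which is 65.9 % of the starting material as intermediate A.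

(The earlier runs and the new flask were computed from invented constants.)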